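**Retrosynthetic overview**

- The strategy rests on ring A (C4a, C5, C6, C7, C8, C8a), whose four adjacent carbons C5–C8 each carry oxygen; all four oxygens and C5–C8 are taken from dimethyl squarate.
- Target 16 ⇐ hydrogenolysis of benzyl ether 15 ⇐ double O-methylation of the 5,8-quinol 14.
- 14 ⇐ thermal ring expansion of cyclobutenone 11: the ketene carbon (future C5) bonds to the pyranone CH carbon (future C4a) and closes ring A onto the finished ring C.
- 11 ⇐ pyranonyl Grignard (from iodide 8 by I/Mg exchange) + dimethyl squarate 9; 8 ⇐ zincation/iodination of 2-aryl-4-pyranone 6 at the CH next to the ring oxygen.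
- 6 ⇐ dehydrogenation of hetero-Diels–Alder adduct 5 ⇐ benzylated aldehyde 2 + Danishefsky's diene 3. Ring order: B purchased, C (steps 2–3), A (step 6).

Key step: step 6

Remark: the target has no stereocentre and is one achiral compound, so no enantiocontrol is needed; the stereocentres of 4, 5, 11 and 13 are transient and are carried racemic.

**Route**

Step 1
Reactants: 1 3-hydroxy-4,5-dimethoxybenzaldehyde
Product: 2 3-benzyloxy-4,5-dimethoxybenzaldehyde
Conditions: BnBr, K2CO3, DMF, rt
Reagents that add atoms: benzyl bromide, BrCc1ccccc1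
Why: Williamson etherification of the only phenol masks the future 3'-hydroxyl as a benzyl ether that should survive Lewis acid, DDQ, amide base, Grignard reagent, heat and alkylation and can be removed last by hydrogenolysis.

Step 2
Reactants: 2 3-benzyloxy-4,5-dimethoxybenzaldehyde; 3 Danishefsky's diene [(E)-1-methoxy-3-(trimethylsilyloxy)buta-1,3-diene]
Product: 5 racemic 2-(3-benzyloxy-4,5-dimethoxyphenyl)-2,3-dihydro-4H-pyran-4-one, via silyl enol ether cycloadduct 4 (not isolated)
Conditions: ZnCl2, THF, rt; then TFA, CH2Cl2, 0 °C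
Reagents that add atoms: none
Why: Lewis-acid-catalysed hetero-Diels–Alder reaction of the aryl aldehyde with the electron-rich diene gives the cycloadduct, from which TFA removes methanol and the silyl group to leave the 2,3-dihydro-4-pyranone; the C2 stereocentre forms racemic and is erased in step 3.

Step 3
Reactants: 5 racemic 2-(3-benzyloxy-4,5-dimethoxyphenyl)-2,3-dihydro-4H-pyran-4-one
Product: 6 2-(3-benzyloxy-4,5-dimethoxyphenyl)-4H-pyran-4-one
Conditions: DDQ, 1,4-dioxane, 100 °C
Reagents that add atoms: none
Why: DDQ dehydrogenation by hydride abstraction from C2–H (benzylic to an electron-rich arene and α to the ring oxygen) and loss of the C3 proton, the reaction type of flavanone-to-flavone oxidation, driven by formation of the cross-conjugated γ-pyranone.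

Step 4
Reactants: 6 2-(3-benzyloxy-4,5-dimethoxyphenyl)-4H-pyran-4-one
Product: 8 2-(3-benzyloxy-4,5-dimethoxyphenyl)-6-iodo-4H-pyran-4-one, via pyranonylzinc chloride 7 (not isolated)
Conditions: TMPZnCl·LiCl, THF, 25 °C; then I2, THF, 0 °C
Reagents that add atoms: iodine, II
Why: Directed deprotonative zincation with the hindered amide base and no added Lewis acid should take the most acidic ring C–H, that on the carbon next to the ring oxygen (the position zincated in chromones), the soft C–Zn species does not attack the pyranone, and iodinolysis fixes the site as an alkenyl iodide.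

Step 5
Reactants: 8 2-(3-benzyloxy-4,5-dimethoxyphenyl)-6-iodo-4H-pyran-4-one; 9 dimethyl squarate
Product: 11 racemic 4-hydroxy-2,3-dimethoxy-4-[6-(3-benzyloxy-4,5-dimethoxyphenyl)-4-oxo-4H-pyran-2-yl]cyclobut-2-en-1-one, via pyranonylmagnesium chloride 10 (not isolated)
Conditions: iPrMgCl·LiCl, THF, −78 °C; then 9, −78 to −40 °C; aq NH4Cl
Reagents that add atoms: none
Why: Iodine–magnesium exchange on the electron-poor alkenyl iodide at −78 °C should outrun attack on the vinylogous ester carbonyl, and the alkenyl Grignard then adds 1,2 to one carbonyl of the squarate as aryl and alkenyl organometallics do; the carbinol carbon forms racemic and becomes the planar C8 in step 6.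

Step 6
Reactants: 11 racemic 4-hydroxy-2,3-dimethoxy-4-[6-(3-benzyloxy-4,5-dimethoxyphenyl)-4-oxo-4H-pyran-2-yl]cyclobut-2-en-1-one
Product: 14 3'-O-benzyl-5,8-dihydroxy-6,7,4',5'-tetramethoxyflavone, via dienylketene 12 (not isolated), via ring-fused cyclohexadienone 13 (not isolated)
Conditions: p-xylene (degassed), 138 °C, Ar
Reagents that add atoms: none
Why: Heating should open the cyclobutenone by conrotatory 4π cleavage of the C1–C4 bond to dienylketene 12, and the hydroxyl, being the donor on C4, rotates outward so that the pyranonyl group lies cis to the ketene. Ring A then closes by a thermal disrotatory 6π electrocyclisation (all-carbon six-membered ring) in which the ketene carbon bonds to the pyranone CH carbon next to the point of attachment (C3 of the pyranone in 11), forming C4a–C5 and giving dienone 13. Enolisation of 13 through its 4a-hydrogen, which lies between two carbonyl groups, aromatises ring A to the 5,8-quinol with the squarate methoxy groups on C6 and C7. The closest known reaction type is the Moore-type ring expansion of 4-aryl-, 4-heteroaryl- and 4-alkenyl-4-hydroxycyclobutenones, of which the pyranonyl case is a new member. No stereocentre survives, since the carbinol centre of 11 and the 4a centre of 13 both become sp2. The step needs outward rotation of the hydroxyl (inward rotation would lead to a butenolide by O–H addition to the ketene) and closure on carbon, and the substrate secures the second because the other neighbour of the attachment carbon is the ring oxygen.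

Step 7
Reactants: 14 3'-O-benzyl-5,8-dihydroxy-6,7,4',5'-tetramethoxyflavone
Product: 15 3'-benzyloxy-5,6,7,8,4',5'-hexamethoxyflavone
Conditions: Me2SO4, K2CO3, acetone, reflux, Ar
Reagents that add atoms: dimethyl sulfate, COS(=O)(=O)OC
Why: Williamson O-methylation of both phenols with excess dimethyl sulfate and carbonate at reflux, conditions that also methylate the hydrogen-bonded 5-hydroxyl of flavones, with oxygen excluded so that the quinol is alkylated before it can be oxidised to the 5,8-quinone.

Step 8
Reactants: 15 3'-benzyloxy-5,6,7,8,4',5'-hexamethoxyflavone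
Product: 16 3'-hydroxy-5,6,7,8,4',5'-hexamethoxyflavone
Conditions: H2 (1 atm), 10% Pd/C, EtOAc–MeOH, rt
Reagents that add atoms: none
Why: Catalytic hydrogenolysis cleaves the benzylic C–O bond of the aryl benzyl ether under neutral conditions and should leave the six methyl ethers (including the acid-labile 5-methoxy) and the conjugated flavone C2=C3 bond in place.

**Compound list**

1 | 3-hydroxy-4,5-dimethoxybenzaldehyde | COc1cc(C=O)cc(O)c1OC | starting material
2 | 3-benzyloxy-4,5-dimethoxybenzaldehyde | COc1cc(C=O)cc(OCc2ccccc2)c1OC | intermediate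
3 | Danishefsky's diene, (E)-1-methoxy-3-(trimethylsilyloxy)buta-1,3-diene | CO/C=C/C(=C)O[Si](C)(C)C | starting material
4 | 2-(3-benzyloxy-4,5-dimethoxyphenyl)-6-methoxy-4-(trimethylsilyloxy)-3,6-dihydro-2H-pyran (racemic, cis/trans mixture; not isolated) | COC1C=C(O[Si](C)(C)C)CC(c2cc(OC)c(OC)c(OCc3ccccc3)c2)O1 | intermediate
5 | racemic 2-(3-benzyloxy-4,5-dimethoxyphenyl)-2,3-dihydro-4H-pyran-4-one | O=C1C=COC(c2cc(OC)c(OC)c(OCc3ccccc3)c2)C1 | intermediate
6 | 2-(3-benzyloxy-4,5-dimethoxyphenyl)-4H-pyran-4-one | O=c1ccoc(-c2cc(OC)c(OC)c(OCc3ccccc3)c2)c1 | intermediate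
7 | [6-(3-benzyloxy-4,5-dimethoxyphenyl)-4-oxo-4H-pyran-2-yl]zinc chloride, LiCl complex (not isolated) | O=c1cc([Zn]Cl)oc(-c2cc(OC)c(OC)c(OCc3ccccc3)c2)c1 | intermediate
8 | 2-(3-benzyloxy-4,5-dimethoxyphenyl)-6-iodo-4H-pyran-4-one | O=c1cc(I)oc(-c2cc(OC)c(OC)c(OCc3ccccc3)c2)c1 | intermediate
9 | dimethyl squarate, 3,4-dimethoxycyclobut-3-ene-1,2-dione | COC1=C(OC)C(=O)C1=O | starting material
10 | [6-(3-benzyloxy-4,5-dimethoxyphenyl)-4-oxo-4H-pyran-2-yl]magnesium chloride, LiCl complex (not isolated) | O=c1cc([Mg]Cl)oc(-c2cc(OC)c(OC)c(OCc3ccccc3)c2)c1 | intermediate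
11 | racemic 4-hydroxy-2,3-dimethoxy-4-[6-(3-benzyloxy-4,5-dimethoxyphenyl)-4-oxo-4H-pyran-2-yl]cyclobut-2-en-1-one | O=c1cc(-c2cc(OC)c(OC)c(OCc3ccccc3)c2)oc(C2(O)C(=O)C(OC)=C2OC)c1 | intermediate
12 | dienylketene, 4-hydroxy-2,3-dimethoxy-4-(6-aryl-4-oxo-4H-pyran-2-yl)buta-1,3-dien-1-one with hydroxyl trans and pyranonyl cis to the ketene-bearing carbon (not isolated) | O=C=C(OC)/C(OC)=C(/O)c1cc(=O)cc(-c2cc(OC)c(OC)c(OCc3ccccc3)c2)o1 | intermediate
13 | racemic 2-(3-benzyloxy-4,5-dimethoxyphenyl)-8-hydroxy-6,7-dimethoxy-4aH-chromene-4,5-dione (not isolated) | O=C1C(OC)=C(OC)C(O)=C2OC(-c3cc(OC)c(OC)c(OCc4ccccc4)c3)=CC(=O)C12 | intermediate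
14 | 3'-O-benzyl-5,8-dihydroxy-6,7,4',5'-tetramethoxyflavone | COc1cc(-c2cc(=O)c3c(O)c(OC)c(OC)c(O)c3o2)cc(OCc2ccccc2)c1OC | intermediate
15 | 3'-benzyloxy-5,6,7,8,4',5'-hexamethoxyflavone | COc1cc(-c2cc(=O)c3c(OC)c(OC)c(OC)c(OC)c3o2)cc(OCc2ccccc2)c1OC | intermediate
16 | 3'-hydroxy-5,6,7,8,4',5'-hexamethoxyflavone | COc1cc(-c2cc(=O)c3c(OC)c(OC)c(OC)c(OC)c3o2)cc(O)c1OC | target

**Step count**

Total steps: 8. Longest linear sequence: 8 steps (1 → 16); 3 and 9 are purchased building blocks.

**Steps most likely to fail**

1. Step 6 (ring expansion). The electrocyclisation onto the electron-poor pyranone double bond may be slow, so that the ketene is consumed by inward-hydroxyl closure to a butenolide or by oligomerisation. The quinol may also oxidise in air to the 5,8-quinone, which a dithionite wash would reduce back. The fallback gives up the squarate and builds ring C last on a ready-made ring A. It sets out from compound 2 and comes back at compound 15. Claisen–Schmidt condensation of 2 with purchased 2'-hydroxy-3',4',5',6'-tetramethoxyacetophenone (CC(=O)c1c(O)c(OC)c(OC)c(OC)c1OC; KOH, EtOH, rt) should give (E)-3-(3-benzyloxy-4,5-dimethoxyphenyl)-1-(2-hydroxy-3,4,5,6-tetramethoxyphenyl)prop-2-en-1-one F1. Oxidative cyclisation of the chalcone (cat. I2, DMSO, 130 °C) then closes the pyranone ring and gives 15.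

2. Step 5 (exchange and addition to the squarate). The magnesiated pyranone may add to unexchanged iodide, isopropylmagnesium chloride may attack the pyranone in a conjugate sense, or the electron-poor Grignard may add too slowly and decay on warming. The adduct may also lose methanol on an acidic work-up. The fallback makes the nucleophile by C–H deprotonation as a more reactive lithium species. It sets out from compound 6 and comes back at compound 11. Slow addition of 6 to LiTMP (THF, −78 °C), so that no free pyranone accumulates, should give [6-(3-benzyloxy-4,5-dimethoxyphenyl)-4-oxo-4H-pyran-2-yl]lithium F2, by analogy with lithiation of uracils and 3-substituted chromones next to the ring heteroatom. The cold solution is transferred onto excess 9 at −78 °C and quenched cold to give 11.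

3. Step 3 (dehydrogenation). Hydride abstraction may be sluggish, or the electron-rich aryl ring and the benzyl ether may be attacked on prolonged heating with DDQ. The fallback sets the oxidation level before ring closure, so no dehydrogenation is needed. It sets out from compound 2 and comes back at compound 6. Aldol addition of the lithium enolate of (E)-4-methoxybut-3-en-2-one (LiHMDS, THF, −78 °C) to 2 should give racemic (E)-5-(3-benzyloxy-4,5-dimethoxyphenyl)-5-hydroxy-1-methoxypent-1-en-3-one F3. Dess–Martin oxidation gives (E)-1-(3-benzyloxy-4,5-dimethoxyphenyl)-5-methoxypent-4-ene-1,3-dione F4. TFA in CH2Cl2 then cyclises the enol oxygen onto the methoxyenone with loss of methanol to give 6.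

**Further compounds**

F1 | step 6 | (E)-3-(3-benzyloxy-4,5-dimethoxyphenyl)-1-(2-hydroxy-3,4,5,6-tetramethoxyphenyl)prop-2-en-1-one | COc1cc(/C=C/C(=O)c2c(O)c(OC)c(OC)c(OC)c2OC)cc(OCc2ccccc2)c1OC
F2 | step 5 | [6-(3-benzyloxy-4,5-dimethoxyphenyl)-4-oxo-4H-pyran-2-yl]lithium | [Li]c1cc(=O)cc(-c2cc(OC)c(OC)c(OCc3ccccc3)c2)o1
F3 | step 3 | racemic (E)-5-(3-benzyloxy-4,5-dimethoxyphenyl)-5-hydroxy-1-methoxypent-1-en-3-one | CO/C=C/C(=O)CC(O)c1cc(OC)c(OC)c(OCc2ccccc2)c1
F4 | step 3 | (E)-1-(3-benzyloxy-4,5-dimethoxyphenyl)-5-methoxypent-4-ene-1,3-dione | CO/C=C/C(=O)CC(=O)c1cc(OC)c(OC)c(OCc2ccccc2)c1
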